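**Plan**

- Retrosynthesis: the C3–Br bond is cut first (final electrophilic bromination). The pyrrole C2=C3 unsaturation and the benzene aromaticity are then traced back to a cis-fused tetrahydroindole, whose C7–C7a and C4–C3a bonds are cut together.
- Enabling feature: the benzenoid run C7(Br)–C6(H)–C5(Br)–C4(H) is the C3–C6 diene of 3,5-dibromo-2H-pyran-2-one. The atoms N1, C2, C3, C3a and C7a form a five-membered cyclic enecarbamate whose C=C supplies C3a and C7a.
- Forward: the five-membered nitrogen ring is bought. The six-membered carbocycle is built onto it by [4+2] cycloaddition and CO2 extrusion, then aromatised to the indoline, N-deprotected, dehydrogenated to the indole and brominated at C3.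
- Stereochemistry: the target is achiral. The only stereocentres (C3a and C7a of the diene, cis by suprafacial addition, racemic) are transient and vanish on aromatisation. Both benzenoid bromines arrive with the pyrone, so the benzene ring is never brominated.

Key step: step 2

Remark: bridged lactone 4 is expected as an endo/exo mixture; only the endo isomer is drawn, since both isomers give the same cis-fused diene 5 once CO2 is lost. Compound 3 is taken as purchased.

**Route**

Step 1
Reactants: 1 coumalic acid
Product: 2 3,5-dibromo-2H-pyran-2-one
Conditions: NBS (2.5 equiv), LiOAc (1.2 equiv), MeCN–H2O, rt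
Reagents that add atoms: N-bromosuccinimide, O=C1CCC(=O)N1Br
Why: Halodecarboxylation (Hunsdiecker-type ipso-bromination of the lithium carboxylate at C5) followed by electrophilic substitution at C3, the second nucleophilic position of the pyrone, is an established one-flask conversion of coumalic acid into this dibromide, and no stereocentre is formed.

Step 2
Reactants: 2 3,5-dibromo-2H-pyran-2-one; 3 tert-butyl 2,3-dihydro-1H-pyrrole-1-carboxylate
Product: 5 tert-butyl cis-5,7-dibromo-2,3,3a,7a-tetrahydro-1H-indole-1-carboxylate (racemic), via bridged lactone cycloadduct 4 (not isolated)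
Conditions: 3 (2 equiv), 2,6-di-tert-butylpyridine (0.1 equiv), BHT (cat.), PhMe, sealed tube, 100 °C, then 140 °C
Reagents that add atoms: none
Why: The electron-poor diene C3–C6 of pyrone 2 and the electron-rich enecarbamate double bond of 3 should combine in an inverse-demand, concerted but asynchronous Diels–Alder reaction of the kind known for 3,5-dibromo-2-pyrone with enol ethers and other donor alkenes, and on further heating the bridged lactone 4 should expel CO2 by retro-[4+2] cleavage, as 2-oxabicyclo[2.2.2]octenones generally do. The six-membered carbocycle closes by intermolecular [4+2] cycloaddition, in which C7–C7a and C4–C3a both form, and CO2 loss unmasks it as the diene C4=C5–C6=C7. The new stereocentres C3a and C7a are set cis because the addition is suprafacial on the ring-bound Z-alkene of 3; endo and exo isomers of 4 differ only in their relation to the lactone bridge and so converge on the same racemic 5. Regioselectivity is the one selectivity the step needs: the nucleophilic β-carbon of 3 bonds to C6, the most electrophilic diene terminus of the pyrone, so the nitrogen-bearing carbon ends next to the C3 bromine, which becomes C7–Br, while the C5 bromine becomes C5–Br. The hindered pyridine buffers traces of HBr, which would otherwise ionise the C7a–N bond of 5 and aromatise it with ring opening.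

Step 3
Reactants: 5 tert-butyl cis-5,7-dibromo-2,3,3a,7a-tetrahydro-1H-indole-1-carboxylate
Product: 6 tert-butyl 5,7-dibromo-2,3-dihydro-1H-indole-1-carboxylate
Conditions: DDQ (1.1 equiv), PhMe, 0 °C to rt (crude 5, freed from excess 3, used at once)
Reagents that add atoms: none
Why: Quinone dehydrogenation of a cyclohexa-1,3-diene to the arene: DDQ should abstract hydride from C7a (stabilised by the diene and the carbamate nitrogen) and the cation should lose the C3a proton, which erases both stereocentres and fixes the bromines at C5 and C7, while one equivalent at room temperature should leave the N-acyl indoline untouched and the hydroquinone precipitates from toluene.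

Step 4
Reactants: 6 tert-butyl 5,7-dibromo-2,3-dihydro-1H-indole-1-carboxylate
Product: 7 5,7-dibromo-2,3-dihydro-1H-indole
Conditions: TFA, CH2Cl2, 0 °C to rt; aq. NaHCO3 work-up
Reagents that add atoms: none
Why: Acidolysis of the tert-butyl carbamate (loss of the tert-butyl cation, then decarboxylation of the carbamic acid) is safe at this stage because C7a–N is now an aryl–nitrogen bond that cannot ionise, and aryl bromides are inert to TFA.

Step 5
Reactants: 7 5,7-dibromo-2,3-dihydro-1H-indole
Product: 8 5,7-dibromo-1H-indole
Conditions: DDQ (1.1 equiv), PhMe, rt
Reagents that add atoms: none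
Why: Dehydrogenation of an N–H indoline to the indole with DDQ (hydride abstraction from C2 assisted by the free nitrogen lone pair, then proton loss from C3) is a standard oxidation driven by the gain of pyrrole aromaticity, and it is run on the free amine because a carbamate would retard the hydride abstraction.

Step 6
Reactants: 8 5,7-dibromo-1H-indole
Product: 9 3,5,7-tribromo-1H-indole
Conditions: NBS (1.0 equiv), DMF, 0 °C, dark
Reagents that add atoms: N-bromosuccinimide, O=C1CCC(=O)N1Br
Why: Electrophilic aromatic substitution at C3, the most nucleophilic position of an indole, with one equivalent of NBS at low temperature should place the third bromine regioselectively, since the benzo ring is already deactivated by two bromines.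

**Compound list**

1 | coumalic acid (2-oxo-2H-pyran-5-carboxylic acid) | O=C(O)c1ccc(=O)oc1 | starting material
2 | 3,5-dibromo-2H-pyran-2-one | O=c1occ(Br)cc1Br | intermediate
3 | tert-butyl 2,3-dihydro-1H-pyrrole-1-carboxylate | CC(C)(C)OC(=O)N1CCC=C1 | starting material
4 | bridged lactone cycloadduct: tert-butyl 5,7-dibromo-2,3,3a,4,7,7a-hexahydro-1H-indole-1-carboxylate bridged from C4 to C7 by –O–C(=O)– (O on C4, C=O on C7; cis ring fusion; endo isomer drawn, pyrrolidine ring on the side of the C5=C6 bridge; racemic; not isolated) | O=C1O[C@H]2C(Br)=C[C@]1(Br)[C@@H]1N(C(=O)OC(C)(C)C)CC[C@@H]12 | intermediate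
5 | tert-butyl cis-5,7-dibromo-2,3,3a,7a-tetrahydro-1H-indole-1-carboxylate (racemic, one enantiomer drawn) | CC(C)(C)OC(=O)N1CC[C@@H]2C=C(Br)C=C(Br)[C@H]12 | intermediate
6 | tert-butyl 5,7-dibromo-2,3-dihydro-1H-indole-1-carboxylate | CC(C)(C)OC(=O)N1CCc2cc(Br)cc(Br)c21 | intermediate
7 | 5,7-dibromo-2,3-dihydro-1H-indole | Brc1cc2CCNc2c(Br)c1 | intermediate
8 | 5,7-dibromo-1H-indole | Brc1cc(Br)c2[nH]ccc2c1 | intermediate
9 | 3,5,7-tribromo-1H-indole | Brc1cc(Br)c2[nH]cc(Br)c2c1 | target

**Summary**

Total steps: 6. Longest linear sequence: 6 steps (1 → 2 → 5 → 6 → 7 → 8 → 9); 3 is purchased.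

Steps most likely to fail:

1. Step 2. The enecarbamate is only moderately electron-rich, so the cycloaddition may be slow. At the temperature then needed, polymerisation of 3, thermolysis of the carbamate, or aromatisation of the diene with loss of HBr or with ring opening at C7a–N may compete. The fallback sets out from 2 and changes the 2π partner to a more nucleophilic one at a higher oxidation level, so that aromatisation occurs by elimination and not by oxidation. Purchased tert-butyl 2-oxopyrrolidine-1-carboxylate F1 would be O-silylated (LiN(SiMe3)2, THF, −78 °C, then TBSOTf) to the silyl ketene N,O-acetal tert-butyl 5-[(tert-butyldimethylsilyl)oxy]-2,3-dihydro-1H-pyrrole-1-carboxylate F2. This should add to 2 in toluene at 60–80 °C with the same regiochemistry (β-carbon to pyrone C6), giving the 7a-silyloxy bridged lactone F3. Loss of CO2 would give the 7a-silyloxy diene F4, which should aromatise spontaneously by loss of tert-butyldimethylsilanol across C7a–C3a. The fallback returns to the route at 6, replacing steps 2 and 3.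

2. Step 3. While isolated 5 is handled with the quinone, the acidic hydroquinone may ionise the C7a–N bond (ring-opening aromatisation), or the quinone may capture the diene by [4+2] addition. The fallback sets out from 4 and merges CO2 extrusion with dehydrogenation, so the diene never accumulates. The cycloaddition would be held at 80–90 °C so that lactone 4 can be isolated and freed from 3. Lactone 4 would then be heated in chlorobenzene at 130–140 °C over excess activated MnO2, a neutral, insoluble oxidant, so that each molecule of 5 is dehydrogenated as soon as it forms. This makes no new compound (F0) and returns at 6.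

3. Step 6. Over-bromination at C2, or acid-promoted bromine migration and decomposition of the N–H 3-bromoindole by traces of HBr, may erode the last step. The fallback sets out from 8 and brominates an N-sulfonyl indole instead. N-Sulfonylation (NaH, TsCl, DMF, 0 °C) would give 5,7-dibromo-1-tosyl-1H-indole F5. Br2 in CH2Cl2, which brominates N-sulfonylindoles at C3 and stops there, would give 3,5,7-tribromo-1-tosyl-1H-indole F6, a robust compound that can be purified. NaOH in H2O–1,4-dioxane at 60 °C would then remove the sulfonyl group and return to the route at 9.

**Further compounds**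

F1 | step 2 | tert-butyl 2-oxopyrrolidine-1-carboxylate | O=C1CCCN1C(=O)OC(C)(C)C
F2 | step 2 | tert-butyl 5-[(tert-butyldimethylsilyl)oxy]-2,3-dihydro-1H-pyrrole-1-carboxylate | CC(C)(C)OC(=O)N1CCC=C1O[Si](C)(C)C(C)(C)C
F3 | step 2 | 7a-silyloxy bridged lactone: tert-butyl 5,7-dibromo-7a-[(tert-butyldimethylsilyl)oxy]-2,3,3a,4,7,7a-hexahydro-1H-indole-1-carboxylate bridged from C4 to C7 by –O–C(=O)– (O on C4, C=O on C7; one diastereomer drawn, racemic) | O=C1O[C@H]2C(Br)=C[C@]1(Br)[C@]1(O[Si](C)(C)C(C)(C)C)N(C(=O)OC(C)(C)C)CC[C@@H]12
F4 | step 2 | tert-butyl cis-5,7-dibromo-7a-[(tert-butyldimethylsilyl)oxy]-2,3,3a,7a-tetrahydro-1H-indole-1-carboxylate (racemic) | CC(C)(C)OC(=O)N1CC[C@@H]2C=C(Br)C=C(Br)[C@]12O[Si](C)(C)C(C)(C)C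
F0 | step 3 | none | none
F5 | step 6 | 5,7-dibromo-1-tosyl-1H-indole | Cc1ccc(cc1)S(=O)(=O)n1ccc2cc(Br)cc(Br)c21
F6 | step 6 | 3,5,7-tribromo-1-tosyl-1H-indole | Cc1ccc(cc1)S(=O)(=O)n1cc(Br)c2cc(Br)cc(Br)c21
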